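The route rests on cutting the C7=C8 olefin, which lies in the 14-membered carbocycle opposite the C1/C14-fused γ-lactone and is later spent in the oxygen ene reaction that creates C7–OOH and the C8=C19 methylene. A sulfur atom inserted between C7 and C8 lets two halves be joined by thiolate alkylation; a Ramberg–Bäcklund reaction then expels SO2, forms C7=C8 and contracts the 15-membered thiacycle to the cembrane ring in one operation, with the C3–C4 epoxide, the 11E olefin and the lactone already in place. The precursor is the 15-membered α-chloro sulfone (chlorine on C7, C19 methyl on C8) carrying the (3S,4S)-epoxide, the saturated lactone and a 13-O-triethylsilyl group.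

Key step: step 19

Remark on numbering: cembrane locants are used throughout; C1 (lactone β-carbon) to C14 (lactone O-bearing carbon) run round the ring, C15 and C16 are the lactone α-carbon and carbonyl, C17 is the exocyclic methylene, and C18, C19, C20 are the methyls on C4, C8, C12.
Remark on stereochemistry: C8 is introduced racemic, and C7 and the sulfoxide sulfur arise as mixtures; all are erased in step 19, so they are left undefined in names and SMILES.
Remark on design: C7 is carried as a chloride (inert to zinc, palladium and CrCl2, still displaced by a thiolate in DMF), the C13 oxygen as a triethylsilyl ether (put on and removed without strong acid next to the epoxide), and sulfur is oxidised in two stages so that the 11E olefin never meets excess peracid.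
Remark on materials: compounds 1, 7 and 14 and the L-fructose-derived ketone of step 7 are taken as commercial.

Step 1
Reactants: 1 (R)-5-(hydroxymethyl)dihydrofuran-2(3H)-one
Product: 2 (R)-5-{[tert-butyl(dimethyl)silyl]oxymethyl}dihydrofuran-2(3H)-one
Conditions: TBSCl, imidazole, DMF, 0 °C → rt
Reagents that add atoms: tert-butyl(chloro)dimethylsilane, CC(C)(C)[Si](C)(C)Cl
Why: Imidazole-mediated silylation of the primary alcohol (the future C13 oxygen) leaves the C14 stereocentre untouched.

Step 2
Reactants: 2 (R)-5-{[tert-butyl(dimethyl)silyl]oxymethyl}dihydrofuran-2(3H)-one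
Product: 4 (R)-5-{[tert-butyl(dimethyl)silyl]oxymethyl}furan-2(5H)-one, via α-phenylselanyl lactone 3 (not isolated)
Conditions: LiN(i-Pr)2, THF, −78 °C; PhSeBr; then H2O2 (30 %), pyridine, CH2Cl2, 0 °C → rt
Reagents that add atoms: none
Why: α-Selenenylation of the lactone enolate and selenoxide syn-elimination give the butenolide without involving the γ-stereocentre (C14).

Step 3
Reactants: 4 (R)-5-{[tert-butyl(dimethyl)silyl]oxymethyl}furan-2(5H)-one
Product: 5 (4S,5R)-5-{[tert-butyl(dimethyl)silyl]oxymethyl}-4-(hydroxymethyl)dihydrofuran-2(3H)-one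
Conditions: MeOH (solvent), benzophenone (cat.), hν (350 nm), degassed, rt
Reagents that add atoms: methanol, CO
Why: Benzophenone-sensitised radical conjugate addition (Giese type) of the hydroxymethyl radical to the butenolide β-carbon occurs anti to the C5 silyloxymethyl group, which sets C1 trans to C14 and brings in C2 as CH2OH.

Step 4
Reactants: 5 (4S,5R)-5-{[tert-butyl(dimethyl)silyl]oxymethyl}-4-(hydroxymethyl)dihydrofuran-2(3H)-one
Product: 6 (4R,5R)-5-{[tert-butyl(dimethyl)silyl]oxymethyl}-4-(iodomethyl)dihydrofuran-2(3H)-one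
Conditions: I2, PPh3, imidazole, CH2Cl2, 0 °C → rt
Reagents that add atoms: iodine, [I][I]
Why: Appel-type iodination of the primary alcohol takes place at a CH2 group, so no stereocentre is affected (the descriptor at C4 changes only through priorities).

Step 5
Reactants: 7 5-chloropent-1-yne
Product: 8 (E)-5-chloro-1-iodo-2-methylpent-1-ene
Conditions: AlMe3 (2 equiv), Cp2ZrCl2 (0.2 equiv), CH2Cl2, 0 °C → rt; then I2, THF, −30 → 0 °C
Reagents that add atoms: trimethylaluminium, C[Al](C)C; iodine, [I][I]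
Why: Zirconium-catalysed syn-methylalumination of the terminal alkyne (Negishi carboalumination) puts methyl on the internal carbon, and iodinolysis with retention gives the E vinyl iodide that will become C3=C4 with C18, the alkyl chloride being inert.

Step 6
Reactants: 6 (4R,5R)-5-{[tert-butyl(dimethyl)silyl]oxymethyl}-4-(iodomethyl)dihydrofuran-2(3H)-one; 8 (E)-5-chloro-1-iodo-2-methylpent-1-ene
Product: 10 (4R,5R)-5-{[tert-butyl(dimethyl)silyl]oxymethyl}-4-[(2E)-6-chloro-3-methylhex-2-en-1-yl]dihydrofuran-2(3H)-one, via alkylzinc iodide 9 (not isolated)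
Conditions: Zn dust (activated with BrCH2CH2Br and Me3SiCl), DMF, rt; then 8, Pd(PPh3)4 (5 mol %), 40 °C
Reagents that add atoms: none
Why: Zinc insertion into the primary carbon–iodine bond gives a lactone-tolerant alkylzinc iodide, and Negishi sp3–sp2 coupling with retention of the vinyl iodide geometry forms C2–C3 and fixes the E-configured C3=C4 olefin.

Step 7
Reactants: 10 (4R,5R)-5-{[tert-butyl(dimethyl)silyl]oxymethyl}-4-[(2E)-6-chloro-3-methylhex-2-en-1-yl]dihydrofuran-2(3H)-one
Product: 11 (4R,5R)-5-{[tert-butyl(dimethyl)silyl]oxymethyl}-4-{[(2S,3S)-3-(3-chloropropyl)-3-methyloxiran-2-yl]methyl}dihydrofuran-2(3H)-one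
Conditions: 1,2:4,5-di-O-isopropylidene-β-L-erythro-2,3-hexodiulo-2,6-pyranose (0.3 equiv), KHSO5 (as 2KHSO5·KHSO4·K2SO4), K2CO3, Bu4NHSO4, MeCN/CH2(OMe)2/aq. Na2B4O7 buffer, 0 °C
Reagents that add atoms: potassium peroxymonosulfate, [K+].[O-]S(=O)(=O)OO
Why: Shi epoxidation through a spiro dioxirane transition state is reagent-controlled; since the D-fructose-derived ketone gives (R,R)-epoxides from E-trisubstituted olefins of this pattern, its enantiomer should set the (3S,4S)-epoxide.

Step 8
Reactants: 11 (4R,5R)-5-{[tert-butyl(dimethyl)silyl]oxymethyl}-4-{[(2S,3S)-3-(3-chloropropyl)-3-methyloxiran-2-yl]methyl}dihydrofuran-2(3H)-one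
Product: 12 (4R,5R)-4-{[(2S,3S)-3-(3-chloropropyl)-3-methyloxiran-2-yl]methyl}-5-(hydroxymethyl)dihydrofuran-2(3H)-one
Conditions: Bu4NF, AcOH (1:1), THF, 0 °C → rt
Reagents that add atoms: none
Why: Acetic-acid-buffered fluoride cleaves the primary silyl ether without opening the lactone or the epoxide and without displacing the chloride.

Step 9
Reactants: 12 (4R,5R)-4-{[(2S,3S)-3-(3-chloropropyl)-3-methyloxiran-2-yl]methyl}-5-(hydroxymethyl)dihydrofuran-2(3H)-one
Product: 13 (2R,3R)-3-{[(2S,3S)-3-(3-chloropropyl)-3-methyloxiran-2-yl]methyl}-5-oxooxolane-2-carbaldehyde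
Conditions: Dess–Martin periodinane, NaHCO3, CH2Cl2, 0 °C → rt; used crude
Reagents that add atoms: none
Why: Buffered Dess–Martin oxidation gives the C13 aldehyde under non-epimerising, non-acidic conditions that spare the epoxide.

Step 10
Reactants: 14 hex-4-yn-1-ol
Product: 15 (E)-4-iodohex-4-en-1-ol
Conditions: Cp2Zr(H)Cl (2.5 equiv), THF, rt → 40 °C; then I2, 0 °C
Reagents that add atoms: iodine, [I][I]
Why: Hydrozirconation adds Zr–H syn across the alkyne, excess reagent equilibrates zirconium to the less hindered methyl-bearing carbon (future C12), and iodinolysis with retention gives the E 2-iodoalkene.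

Step 11
Reactants: 15 (E)-4-iodohex-4-en-1-ol
Product: 16 (E)-4-iodohex-4-enal
Conditions: Dess–Martin periodinane, NaHCO3, CH2Cl2, 0 °C → rt
Reagents that add atoms: none
Why: Dess–Martin oxidation of the primary alcohol stops at the aldehyde and does not touch the vinyl iodide.

Step 12
Reactants: 16 (E)-4-iodohex-4-enal
Product: 17 (E)-6-iodohept-5-en-2-ol (racemic)
Conditions: MeMgBr, Et2O, −78 °C
Reagents that add atoms: methylmagnesium bromide, C[Mg]Br
Why: Grignard addition brings in the C19 methyl and the C8 carbinol (racemic, since C8 is destroyed later), the vinyl iodide being inert at low temperature.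

Step 13
Reactants: 17 (E)-6-iodohept-5-en-2-ol (racemic)
Product: 18 S-[(E)-6-iodohept-5-en-2-yl] ethanethioate (racemic)
Conditions: PPh3, diisopropyl azodicarboxylate, AcSH, THF, 0 °C → rt
Reagents that add atoms: thioacetic acid, CC(=O)S
Why: Mitsunobu reaction with thioacetic acid as the pronucleophile places sulfur on C8 by SN2 displacement of the activated secondary alcohol.

Step 14
Reactants: 13 (2R,3R)-3-{[(2S,3S)-3-(3-chloropropyl)-3-methyloxiran-2-yl]methyl}-5-oxooxolane-2-carbaldehyde; 18 S-[(E)-6-iodohept-5-en-2-yl] ethanethioate (racemic)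
Product: 19 S-[(5E,7S)-7-hydroxy-6-methyl-7-{(2R,3R)-3-{[(2S,3S)-3-(3-chloropropyl)-3-methyloxiran-2-yl]methyl}-5-oxooxolan-2-yl}hept-5-en-2-yl] ethanethioate (C8 epimers)
Conditions: CrCl2 (6 equiv), NiCl2 (1 mol %), degassed DMSO, rt; 18 in excess
Reagents that add atoms: none
Why: Nozaki–Hiyama–Kishi vinylation forms C12–C13 with retention of the 11E geometry; the vinylchromium adds only to the aldehyde (thioester, lactone and alkyl chloride untouched), and polar Felkin–Anh control by the C14 lactone oxygen should favour the 13,14-anti (13S) alcohol, the 13-epimer being removed by chromatography.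

Step 15
Reactants: 19 S-[(5E,7S)-7-hydroxy-6-methyl-7-{(2R,3R)-3-{[(2S,3S)-3-(3-chloropropyl)-3-methyloxiran-2-yl]methyl}-5-oxooxolan-2-yl}hept-5-en-2-yl] ethanethioate (C8 epimers)
Product: 20 S-[(5E,7S)-6-methyl-7-{(2R,3R)-3-{[(2S,3S)-3-(3-chloropropyl)-3-methyloxiran-2-yl]methyl}-5-oxooxolan-2-yl}-7-(triethylsilyloxy)hept-5-en-2-yl] ethanethioate (C8 epimers)
Conditions: Et3SiCl, imidazole, 4-(dimethylamino)pyridine (cat.), DMF, 0 °C → rt
Reagents that add atoms: chlorotriethylsilane, CC[Si](Cl)(CC)CC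
Why: Imidazole-mediated silylation protects the C13 alcohol without the Lewis-acidic silyl triflates that could open the neighbouring trisubstituted epoxide.

Step 16
Reactants: 20 S-[(5E,7S)-6-methyl-7-{(2R,3R)-3-{[(2S,3S)-3-(3-chloropropyl)-3-methyloxiran-2-yl]methyl}-5-oxooxolan-2-yl}-7-(triethylsilyloxy)hept-5-en-2-yl] ethanethioate (C8 epimers)
Product: 22 15-membered cyclic sulfide (sulfur bridging C7/C8; 13-O-triethylsilyl; C8 epimers), via thiol 21 (not isolated)
Conditions: H2NNH2·AcOH, degassed DMF, rt; then syringe-pump addition to Cs2CO3, DMF, 50 °C (final 1 mM)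
Reagents that add atoms: none
Why: Chemoselective hydrazinolysis of the thioacetate frees the thiol, and the cesium thiolate closes the 15-membered ring by SN2 displacement of the primary C7 chloride under high dilution, the alternative attack on the epoxide requiring a strained 11-membered ring.

Step 17
Reactants: 22 15-membered cyclic sulfide (sulfur bridging C7/C8; 13-O-triethylsilyl; C8 epimers)
Product: 24 15-membered cyclic α-chloro sulfoxide (chlorine on C7; mixture of epimers), via α-chloro sulfide 23 (not isolated)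
Conditions: NCS (1.05 equiv), CH2Cl2, 0 °C; then mCPBA (1.0 equiv), −78 → −40 °C
Reagents that add atoms: N-chlorosuccinimide, ClN1C(=O)CCC1=O; 3-chloroperoxybenzoic acid, OOC(=O)c1cccc(Cl)c1
Why: S-chlorination by NCS, deprotonation of the chlorosulfonium ion at the C7 methylene (favoured over the C8 methine) and return of chloride to carbon give the α-chloro sulfide, which is oxidised at once with one equivalent of peracid at low temperature, where sulfur reacts far faster than the 11E olefin (a C8 chloride, if formed, would converge in step 19).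

Step 18
Reactants: 24 15-membered cyclic α-chloro sulfoxide (chlorine on C7; mixture of epimers)
Product: 25 15-membered cyclic α-chloro sulfone (sulfur bridging C7/C8; chlorine on C7; 13-O-triethylsilyl; C7/C8 epimers)
Conditions: KHSO5 (as 2KHSO5·KHSO4·K2SO4), NaHCO3, THF/MeOH/H2O, 0 °C → rt
Reagents that add atoms: potassium peroxymonosulfate, [K+].[O-]S(=O)(=O)OO
Why: Buffered peroxymonosulfate oxidises the sulfoxide to the sulfone but does not epoxidise an isolated olefin in the absence of a ketone mediator, so the 11E olefin, epoxide, silyl ether and lactone should survive.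

Step 19
Reactants: 25 15-membered cyclic α-chloro sulfone (sulfur bridging C7/C8; chlorine on C7; 13-O-triethylsilyl; C7/C8 epimers)
Product: 27 (1R,3S,4S,7E,11E,13S,14R)-3,4-epoxy-13-(triethylsilyloxy)cembra-7,11-dien-16,14-olide, via thiirane 1,1-dioxide 26 (not isolated)
Conditions: KOC(CH3)3 (4 equiv), THF, −78 → 0 °C
Reagents that add atoms: none
Why: The base removes the C8 methine proton next to the sulfone, and the carbanion displaces chloride from C7 in an intramolecular 1,3-substitution (3-exo-tet) to give thiirane 1,1-dioxide 26, which loses SO2 by cheletropic extrusion to form the C7=C8 bond. This is a Ramberg–Bäcklund olefination of a macrocyclic α-halo sulfone, so the 14-membered carbocycle is closed by contraction of the 15-membered thiacycle and not by a carbon–carbon macrocyclisation. No stereocentre is created; C7 and C8 both become sp2, which is why their epimer mixtures converge on one product. The step needs the E geometry (C6 trans to C9): under strongly basic conditions the thiirane dioxide can epimerise at C7, its only α-hydrogen, to the less strained isomer with C6 and C9 on opposite faces before SO2 is lost, and a 14-membered ring accommodates an E trisubstituted olefin well. The lactone is only enolised reversibly at C15 (no β-leaving group, C1 not affected), and the chloro-sulfonyl carbanion at C7 is a poor nucleophile toward the fully substituted C4 of the epoxide, so low temperature and excess base should keep both groups intact.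

Step 20
Reactants: 27 (1R,3S,4S,7E,11E,13S,14R)-3,4-epoxy-13-(triethylsilyloxy)cembra-7,11-dien-16,14-olide
Product: 28 (1R,3S,4S,7E,11E,13S,14R)-17-(dimethylamino)-3,4-epoxy-13-(triethylsilyloxy)cembra-7,11-dien-16,14-olide (C15 epimers)
Conditions: LiN(i-Pr)2, THF, −78 °C; then CH2=NMe2 iodide, −78 °C → rt
Reagents that add atoms: N,N-dimethylmethyleneiminium iodide, C=[N+](C)C.[I-]
Why: Mannich reaction of the lactone lithium enolate with Eschenmoser's salt brings in C17 at C15, the only enolisable position, whose configuration is irrelevant.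

Step 21
Reactants: 28 (1R,3S,4S,7E,11E,13S,14R)-17-(dimethylamino)-3,4-epoxy-13-(triethylsilyloxy)cembra-7,11-dien-16,14-olide (C15 epimers)
Product: 30 (1R,3S,4S,7E,11E,13S,14R)-3,4-epoxy-13-(triethylsilyloxy)cembra-7,11,15(17)-trien-16,14-olide, via trimethylammonium iodide 29 (not isolated)
Conditions: MeI, MeOH, rt; then NaHCO3 (aq.), CH2Cl2, rt
Reagents that add atoms: none
Why: Quaternisation of the amine and mild-base β-elimination (Hofmann type, E1cB through the lactone enolate) give the α-methylene lactone without strong base.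

Step 22
Reactants: 30 (1R,3S,4S,7E,11E,13S,14R)-3,4-epoxy-13-(triethylsilyloxy)cembra-7,11,15(17)-trien-16,14-olide
Product: 31 (1R,3S,4S,7E,11E,13S,14R)-3,4-epoxy-13-hydroxycembra-7,11,15(17)-trien-16,14-olide
Conditions: HF·pyridine, pyridine, THF, 0 °C → rt
Reagents that add atoms: none
Why: Pyridine-buffered HF removes the triethylsilyl ether under non-basic conditions, which avoids oxa-Michael addition of the C13 alkoxide to the methylene lactone and spares the epoxide.

Step 23
Reactants: 31 (1R,3S,4S,7E,11E,13S,14R)-3,4-epoxy-13-hydroxycembra-7,11,15(17)-trien-16,14-olide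
Product: 32 (1R,3S,4S,7E,11E,13S,14R)-13-acetoxy-3,4-epoxycembra-7,11,15(17)-trien-16,14-olide
Conditions: Ac2O, Et3N, 4-(dimethylamino)pyridine (cat.), CH2Cl2, 0 °C
Reagents that add atoms: acetic anhydride, CC(=O)OC(C)=O
Why: Nucleophile-catalysed acylation of the secondary allylic alcohol proceeds with retention at C13.

Step 24
Reactants: 32 (1R,3S,4S,7E,11E,13S,14R)-13-acetoxy-3,4-epoxycembra-7,11,15(17)-trien-16,14-olide
Product: 33 CNP0166375.1, (1R,3S,4S,7S,11E,13S,14R)-13-acetoxy-3,4-epoxy-7-hydroperoxycembra-8(19),11,15(17)-trien-16,14-olide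
Conditions: O2, 5,10,15,20-tetraphenylporphyrin (cat.), hν (visible), CH2Cl2, −20 °C, partial conversion; HPLC
Reagents that add atoms: oxygen, O=O
Why: In this Schenck ene reaction singlet oxygen should choose the electron-rich C7=C8 olefin over C11=C12 (deactivated by the allylic acetate) and the electron-poor methylene lactone, bond to C7 while taking a hydrogen from the C19 methyl on the more substituted side of the E olefin (cis effect), and approach from the outer face of the ring, which is expected to give the 7S hydroperoxide, isomers being removed by HPLC.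

Compound list
1 | (R)-5-(hydroxymethyl)dihydrofuran-2(3H)-one | OC[C@@H]1OC(=O)CC1 | starting material
2 | (R)-5-{[tert-butyl(dimethyl)silyl]oxymethyl}dihydrofuran-2(3H)-one | CC(C)(C)[Si](C)(C)OC[C@@H]1OC(=O)CC1 | intermediate
3 | (5R)-5-{[tert-butyl(dimethyl)silyl]oxymethyl}-3-(phenylselanyl)dihydrofuran-2(3H)-one (C3 epimers) | CC(C)(C)[Si](C)(C)OC[C@@H]1OC(=O)C([Se]c2ccccc2)C1 | intermediate
4 | (R)-5-{[tert-butyl(dimethyl)silyl]oxymethyl}furan-2(5H)-one | CC(C)(C)[Si](C)(C)OC[C@@H]1OC(=O)C=C1 | intermediate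
5 | (4S,5R)-5-{[tert-butyl(dimethyl)silyl]oxymethyl}-4-(hydroxymethyl)dihydrofuran-2(3H)-one | CC(C)(C)[Si](C)(C)OC[C@@H]1OC(=O)C[C@H]1CO | intermediate
6 | (4R,5R)-5-{[tert-butyl(dimethyl)silyl]oxymethyl}-4-(iodomethyl)dihydrofuran-2(3H)-one | CC(C)(C)[Si](C)(C)OC[C@@H]1OC(=O)C[C@H]1CI | intermediate
7 | 5-chloropent-1-yne | C#CCCCCl | starting material
8 | (E)-5-chloro-1-iodo-2-methylpent-1-ene | ClCCC/C(C)=C/I | intermediate
9 | {[(2R,3R)-2-{[tert-butyl(dimethyl)silyl]oxymethyl}-5-oxooxolan-3-yl]methyl}zinc iodide | CC(C)(C)[Si](C)(C)OC[C@@H]1OC(=O)C[C@H]1C[Zn]I | intermediate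
10 | (4R,5R)-5-{[tert-butyl(dimethyl)silyl]oxymethyl}-4-[(2E)-6-chloro-3-methylhex-2-en-1-yl]dihydrofuran-2(3H)-one | CC(C)(C)[Si](C)(C)OC[C@@H]1OC(=O)C[C@H]1C/C=C(\C)CCCCl | intermediate
11 | (4R,5R)-5-{[tert-butyl(dimethyl)silyl]oxymethyl}-4-{[(2S,3S)-3-(3-chloropropyl)-3-methyloxiran-2-yl]methyl}dihydrofuran-2(3H)-one | CC(C)(C)[Si](C)(C)OC[C@@H]1OC(=O)C[C@H]1C[C@@H]2O[C@@]2(C)CCCCl | intermediate
12 | (4R,5R)-4-{[(2S,3S)-3-(3-chloropropyl)-3-methyloxiran-2-yl]methyl}-5-(hydroxymethyl)dihydrofuran-2(3H)-one | OC[C@@H]1OC(=O)C[C@H]1C[C@@H]2O[C@@]2(C)CCCCl | intermediate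
13 | (2R,3R)-3-{[(2S,3S)-3-(3-chloropropyl)-3-methyloxiran-2-yl]methyl}-5-oxooxolane-2-carbaldehyde | O=C[C@@H]1OC(=O)C[C@H]1C[C@@H]2O[C@@]2(C)CCCCl | intermediate
14 | hex-4-yn-1-ol | CC#CCCCO | starting material
15 | (E)-4-iodohex-4-en-1-ol | C/C(I)=C\CCCO | intermediate
16 | (E)-4-iodohex-4-enal | C/C(I)=C\CCC=O | intermediate
17 | (E)-6-iodohept-5-en-2-ol (racemic) | C/C(I)=C\CCC(C)O | intermediate
18 | S-[(E)-6-iodohept-5-en-2-yl] ethanethioate (racemic) | C/C(I)=C\CCC(C)SC(C)=O | intermediate
19 | S-[(5E,7S)-7-hydroxy-6-methyl-7-{(2R,3R)-3-{[(2S,3S)-3-(3-chloropropyl)-3-methyloxiran-2-yl]methyl}-5-oxooxolan-2-yl}hept-5-en-2-yl] ethanethioate (C8 epimers; cembrane 13S) | CC(=O)SC(C)CC/C=C(\C)[C@H](O)[C@@H]1OC(=O)C[C@H]1C[C@@H]2O[C@@]2(C)CCCCl | intermediate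
20 | S-[(5E,7S)-6-methyl-7-{(2R,3R)-3-{[(2S,3S)-3-(3-chloropropyl)-3-methyloxiran-2-yl]methyl}-5-oxooxolan-2-yl}-7-(triethylsilyloxy)hept-5-en-2-yl] ethanethioate (C8 epimers) | CC(=O)SC(C)CC/C=C(\C)[C@H](O[Si](CC)(CC)CC)[C@@H]1OC(=O)C[C@H]1C[C@@H]2O[C@@]2(C)CCCCl | intermediate
21 | (4R,5R)-4-{[(2S,3S)-3-(3-chloropropyl)-3-methyloxiran-2-yl]methyl}-5-[(1S,2E)-2-methyl-6-sulfanyl-1-(triethylsilyloxy)hept-2-en-1-yl]dihydrofuran-2(3H)-one (C8 epimers) | SC(C)CC/C=C(\C)[C@H](O[Si](CC)(CC)CC)[C@@H]1OC(=O)C[C@H]1C[C@@H]2O[C@@]2(C)CCCCl | intermediate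
22 | 15-membered cyclic sulfide: (1R,3S,4S,11E,13S,14R)-3,4-epoxy-13-(triethylsilyloxy)-7,8-seco-cembr-11-en-16,14-olide closed through a sulfur atom between C7 and C8 (C8 epimers) | C1/C=C(\C)[C@H](O[Si](CC)(CC)CC)[C@@H]2OC(=O)C[C@H]2C[C@@H]2O[C@@]2(C)CCCSC(C)C1 | intermediate
23 | 7-chloro derivative of 22 (α-chloro sulfide; C7 and C8 epimers) | C1/C=C(\C)[C@H](O[Si](CC)(CC)CC)[C@@H]2OC(=O)C[C@H]2C[C@@H]2O[C@@]2(C)CCC(Cl)SC(C)C1 | intermediate
24 | S-oxide of 23 (α-chloro sulfoxide; epimers at C7, C8 and sulfur) | C1/C=C(\C)[C@H](O[Si](CC)(CC)CC)[C@@H]2OC(=O)C[C@H]2C[C@@H]2O[C@@]2(C)CCC(Cl)S(=O)C(C)C1 | intermediate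
25 | S,S-dioxide of 23 (15-membered α-chloro sulfone, sulfur between C7 and C8, chlorine on C7; C7 and C8 epimers) | C1/C=C(\C)[C@H](O[Si](CC)(CC)CC)[C@@H]2OC(=O)C[C@H]2C[C@@H]2O[C@@]2(C)CCC(Cl)S(=O)(=O)C(C)C1 | intermediate
26 | (1R,3S,4S,11E,13S,14R)-3,4-epoxy-7,8-epithio-13-(triethylsilyloxy)cembr-11-en-16,14-olide S,S-dioxide (thiirane 1,1-dioxide fused at C7–C8) | C1/C=C(\C)[C@H](O[Si](CC)(CC)CC)[C@@H]2OC(=O)C[C@H]2C[C@@H]2O[C@@]2(C)CCC3S(=O)(=O)C3(C)C1 | intermediate
27 | (1R,3S,4S,7E,11E,13S,14R)-3,4-epoxy-13-(triethylsilyloxy)cembra-7,11-dien-16,14-olide | C1/C=C(\C)[C@H](O[Si](CC)(CC)CC)[C@@H]2OC(=O)C[C@H]2C[C@@H]2O[C@@]2(C)CC/C=C(\C)C1 | intermediate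
28 | (1R,3S,4S,7E,11E,13S,14R)-17-(dimethylamino)-3,4-epoxy-13-(triethylsilyloxy)cembra-7,11-dien-16,14-olide (C15 epimers) | C1/C=C(\C)[C@H](O[Si](CC)(CC)CC)[C@@H]2OC(=O)C(CN(C)C)[C@H]2C[C@@H]2O[C@@]2(C)CC/C=C(\C)C1 | intermediate
29 | N-methyl quaternary ammonium iodide of 28 (17-trimethylammonio) | C1/C=C(\C)[C@H](O[Si](CC)(CC)CC)[C@@H]2OC(=O)C(C[N+](C)(C)C)[C@H]2C[C@@H]2O[C@@]2(C)CC/C=C(\C)C1.[I-] | intermediate
30 | (1R,3S,4S,7E,11E,13S,14R)-3,4-epoxy-13-(triethylsilyloxy)cembra-7,11,15(17)-trien-16,14-olide | C1/C=C(\C)[C@H](O[Si](CC)(CC)CC)[C@@H]2OC(=O)C(=C)[C@H]2C[C@@H]2O[C@@]2(C)CC/C=C(\C)C1 | intermediate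
31 | (1R,3S,4S,7E,11E,13S,14R)-3,4-epoxy-13-hydroxycembra-7,11,15(17)-trien-16,14-olide | C1/C=C(\C)[C@H](O)[C@@H]2OC(=O)C(=C)[C@H]2C[C@@H]2O[C@@]2(C)CC/C=C(\C)C1 | intermediate
32 | (1R,3S,4S,7E,11E,13S,14R)-13-acetoxy-3,4-epoxycembra-7,11,15(17)-trien-16,14-olide | C1/C=C(\C)[C@H](OC(C)=O)[C@@H]2OC(=O)C(=C)[C@H]2C[C@@H]2O[C@@]2(C)CC/C=C(\C)C1 | intermediate
33 | CNP0166375.1, (1R,3S,4S,7S,11E,13S,14R)-13-acetoxy-3,4-epoxy-7-hydroperoxycembra-8(19),11,15(17)-trien-16,14-olide | C=C1CC/C=C(\C)[C@H](OC(C)=O)[C@@H]2OC(=O)C(=C)[C@H]2C[C@@H]2O[C@@]2(C)CC[C@@H]1OO | target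

Total step count: 24 steps.
Longest linear sequence: 19 steps (steps 1–4, 6–9 and 14–24).

Steps most likely to fail

Step 19 (ring contraction). What may go wrong: the thiirane dioxide may lose SO2 before it equilibrates, or the ring may prefer the other geometry, so that the 7Z olefin forms; slow removal of the hindered C8 proton may also leave time for base-induced damage to the lactone and epoxide. Fallback (sulfur extrusion in the open chain, ring closure by chromium-mediated vinylation): the route sets out from epoxide 11 and thioacetate 18. Hydrazine acetate followed by Cs2CO3 in DMF joins them by S-alkylation at C7 to the open-chain sulfide F1. NCS and then mCPBA (2.2 equiv, no electron-rich olefin being present at this stage) give the open-chain α-chloro sulfone F2. KOC(CH3)3 in THF gives the open-chain 7E diene vinyl iodide F3, whose geometrical isomers can be separated on AgNO3-impregnated silica without any ring constraint. Bu4NF/AcOH frees the primary alcohol F4, and Dess–Martin oxidation gives the aldehyde F5. CrCl2/NiCl2 in DMSO at high dilution closes the 14-membered ring at C12–C13 to the macrocyclic 13S alcohol F6 (13-epimer separated). Et3SiCl/imidazole then returns to the route at 27.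

Step 24 (oxygen ene reaction). What may go wrong: hydrogen abstraction from C6 instead of C19 (tertiary C8 hydroperoxide), attack on the wrong face of C7=C8, or competing oxygenation of C11=C12. Fallback (oxygenate before the protecting-group exchange and carry the hydroperoxide masked): the route sets out from silyl ether 30, in which the bulky triethylsilyloxy group shields C11=C12 and biases the ring conformation differently. Sensitised photooxygenation gives the silylated 7S hydroperoxide F7, which is purified at this stage. 2-Methoxypropene with catalytic pyridinium p-toluenesulfonate masks it as the peroxyketal F8. Bu4NF/AcOH removes the silyl group to give the alcohol F9, and Ac2O/4-(dimethylamino)pyridine gives the acetate F10. Brief AcOH/THF/H2O hydrolysis of the peroxyketal returns to the route at 33.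

Step 17 (α-chlorination and first oxidation). What may go wrong: trapping of the transient sulfur-stabilised cation at C7 by the epoxide oxygen (five-membered oxonium ion), double chlorination, or hydrolysis of the α-chloro sulfide before it is oxidised. Fallback (oxidise first, chlorinate under basic conditions): the route sets out from sulfide 22. NaIO4 in MeOH/THF/H2O at 0 °C gives the cyclic sulfoxide F11. NCS with K2CO3 in CH2Cl2 then chlorinates the sulfoxide α-carbon by base-mediated deprotonation of the chlorooxosulfonium ion, which favours the C7 methylene and avoids a free thionium ion. This returns to the route at 24.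

Further compounds
F1 | step 19 | open-chain sulfide from 11 and 18 (sulfur between C7 and C8; primary O-tert-butyldimethylsilyl; E vinyl iodide at C12; C8 epimers) | CC(C)(C)[Si](C)(C)OC[C@@H]1OC(=O)C[C@H]1C[C@@H]2O[C@@]2(C)CCCSC(C)CC/C=C(\C)I
F2 | step 19 | open-chain α-chloro sulfone (chlorine on C7; C7 and C8 epimers) | CC(C)(C)[Si](C)(C)OC[C@@H]1OC(=O)C[C@H]1C[C@@H]2O[C@@]2(C)CCC(Cl)S(=O)(=O)C(C)CC/C=C(\C)I
F3 | step 19 | open-chain (7E,11E)-diene with C12 iodide and primary O-tert-butyldimethylsilyl group | CC(C)(C)[Si](C)(C)OC[C@@H]1OC(=O)C[C@H]1C[C@@H]2O[C@@]2(C)CC/C=C(\C)CC/C=C(\C)I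
F4 | step 19 | open-chain (7E,11E)-diene C13 primary alcohol | OC[C@@H]1OC(=O)C[C@H]1C[C@@H]2O[C@@]2(C)CC/C=C(\C)CC/C=C(\C)I
F5 | step 19 | open-chain (7E,11E)-diene C13 aldehyde | O=C[C@@H]1OC(=O)C[C@H]1C[C@@H]2O[C@@]2(C)CC/C=C(\C)CC/C=C(\C)I
F6 | step 19 | (1R,3S,4S,7E,11E,13S,14R)-3,4-epoxy-13-hydroxycembra-7,11-dien-16,14-olide | C1/C=C(\C)[C@H](O)[C@@H]2OC(=O)C[C@H]2C[C@@H]2O[C@@]2(C)CC/C=C(\C)C1
F7 | step 24 | (1R,3S,4S,7S,11E,13S,14R)-3,4-epoxy-7-hydroperoxy-13-(triethylsilyloxy)cembra-8(19),11,15(17)-trien-16,14-olide | C=C1CC/C=C(\C)[C@H](O[Si](CC)(CC)CC)[C@@H]2OC(=O)C(=C)[C@H]2C[C@@H]2O[C@@]2(C)CC[C@@H]1OO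
F8 | step 24 | 7-(2-methoxypropan-2-ylperoxy) derivative of F7 (peroxyketal) | C=C1CC/C=C(\C)[C@H](O[Si](CC)(CC)CC)[C@@H]2OC(=O)C(=C)[C@H]2C[C@@H]2O[C@@]2(C)CC[C@@H]1OOC(C)(C)OC
F9 | step 24 | 13-hydroxy peroxyketal | C=C1CC/C=C(\C)[C@H](O)[C@@H]2OC(=O)C(=C)[C@H]2C[C@@H]2O[C@@]2(C)CC[C@@H]1OOC(C)(C)OC
F10 | step 24 | 13-acetoxy peroxyketal | C=C1CC/C=C(\C)[C@H](OC(C)=O)[C@@H]2OC(=O)C(=C)[C@H]2C[C@@H]2O[C@@]2(C)CC[C@@H]1OOC(C)(C)OC
F11 | step 17 | S-oxide of 22 (15-membered cyclic sulfoxide; epimers at C8 and sulfur) | C1/C=C(\C)[C@H](O[Si](CC)(CC)CC)[C@@H]2OC(=O)C[C@H]2C[C@@H]2O[C@@]2(C)CCCS(=O)C(C)C1
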